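**Plan**

- Retrosynthesis: the ring B acid is unmasked from its benzyl ester last. The first skeletal cut is the depside C(=O)–O bond between the C1' carbonyl of ring A and O4 of ring B. The second cut takes out the C6'–pentyl and C1'–CO2H bonds of ring A together.
- Enabling feature: in ring A the pentyl-bearing C6' and the carbonyl-bearing C1' are adjacent, and C1' has the C2' methoxy on its other side. This is the pattern left when a nucleophile and an electrophile add across a 3-methoxyaryne.
- Forward, ring A: 1-bromopentane 1 gives pentylmagnesium bromide 2. Then 1-fluoro-3,5-dimethoxybenzene 3, 2 and CO2 4 pass through 5, 6 and 7 to acid 8 in one flask.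
- Forward, ring B and union: olivetol 9 is carboxylated to 10 and esterified with benzyl bromide 11 to give 12. Acid 8 and 12 are joined through 13 to 14, and hydrogenolysis gives target 15.
- Both benzene rings are bought and no ring is formed. The target has no stereocentre and no double-bond geometry to control.

Key step: step 2

Remark: primed locants denote ring A (the acyl ring) and unprimed ones ring B; once 2 has been added, lithium–magnesium exchange at the fluorinated aryl carbon may precede loss of fluoride, which leads to the same aryne, and the equation is written for loss of LiF.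

Step 1
Reactants: 1 1-bromopentane
Product: 2 pentylmagnesium bromide
Conditions: Mg turnings, THF, 35–40 °C; titrated and used as a solution
Reagents that add atoms: magnesium, [Mg]
Why: Grignard formation by insertion of magnesium into a primary C–Br bond, run dilute and below reflux so that Wurtz coupling stays minor.

Step 2
Reactants: 3 1-fluoro-3,5-dimethoxybenzene, 2 pentylmagnesium bromide, 4 carbon dioxide
Product: 8 2,4-dimethoxy-6-pentylbenzoic acid, via 2-fluoro-4,6-dimethoxyphenyllithium 5 (not isolated), via 3,5-dimethoxybenzyne 6 (not isolated), via 2,4-dimethoxy-6-pentylphenylmagnesium bromide 7 (not isolated)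
Conditions: s-BuLi (1.0 equiv), THF, −78 °C; 2 (3 equiv), −78 °C → rt, then 40 °C; dry CO2 gas, 0 °C; aq. HCl
Reagents that add atoms: none
Why: s-BuLi removes the ring proton of 3 that lies between fluorine and a methoxy (two equivalent sites, each acidified by both neighbours and most strongly by fluorine), giving 5, which persists at −78 °C and ejects LiF on warming to give aryne 6. The σ-withdrawing methoxy next to the triple bond of 6 distorts it so that the carbon meta to that methoxy (the former C–F carbon) is the more electrophilic end; the pentyl group of 2 bonds there and magnesium arrives at the carbon ortho to the methoxy, where the charge is stabilised inductively and by O→Mg coordination, giving 7. CO2 then inserts into the C–Mg bond of 7, so the C6'–pentyl and C1'–CO2H bonds are both made in one flask while the remote methoxy becomes the C4' methoxy; no ring closes and no stereocentre is created. The closest known reaction type is the tandem aryne carbometalation–electrophile quench, in which a lithiated haloarene is warmed with a Grignard or alkyllithium reagent and the new aryl-metal is trapped, a sequence already applied to fluoroanisoles to make 6-alkyl-2-methoxybenzoic acids. Three selectivities are needed: the site of lithiation, secured by fluorine (metalation between the two methoxys cannot lead to an aryne and only costs material); the direction of addition, secured by the flanking methoxy; and capture of 6 by 2 in preference to 5 or 7, secured by the threefold charge of 2 and by using no more than one equivalent of s-BuLi.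

Step 3
Reactants: 9 olivetol (5-pentylbenzene-1,3-diol)
Product: 10 olivetolic acid (2,4-dihydroxy-6-pentylbenzoic acid)
Conditions: MeOMgOCO2Me (2 M in DMF, 4 equiv), 120 °C, Ar; cold 1 M HCl
Reagents that add atoms: methyl magnesium carbonate, COC(=O)O[Mg]OC
Why: Kolbe–Schmitt-type ortho-carboxylation with methyl magnesium carbonate, in which the magnesium phenoxide takes up CO2 at the ring carbon ortho to one hydroxyl and para to the other, and chelation of magnesium by the emerging salicylate holds the reversible carboxylation on the product side until the cold acid quench.

Step 4
Reactants: 10 olivetolic acid, 11 benzyl bromide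
Product: 12 benzyl olivetolate (benzyl 2,4-dihydroxy-6-pentylbenzoate)
Conditions: KHCO3 (1.2 equiv), DMF, rt
Reagents that add atoms: none
Why: SN2 alkylation of the carboxylate, since KHCO3 ionises only the carboxylic acid and leaves both phenols protonated, and room temperature avoids decarboxylation of the salicylic-type acid.

Step 5
Reactants: 8 2,4-dimethoxy-6-pentylbenzoic acid, 12 benzyl olivetolate
Product: 14 benzyl 4-[(2,4-dimethoxy-6-pentylbenzoyl)oxy]-2-hydroxy-6-pentylbenzoate, via mixed trifluoroacetic anhydride 13 (not isolated)
Conditions: (CF3CO)2O (3 equiv), toluene, 0 °C → rt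
Reagents that add atoms: none
Why: Mixed-anhydride esterification as commonly used for depsides, in which 13 ionises readily to an acylium ion stabilised by the ortho and para methoxys and so overcomes the 2,6-disubstitution of ring A, while only the free 4-hydroxyl of 12 should be acylated because the 2-hydroxyl is locked in a hydrogen bond to the neighbouring ester carbonyl.

Step 6
Reactants: 14 benzyl 4-[(2,4-dimethoxy-6-pentylbenzoyl)oxy]-2-hydroxy-6-pentylbenzoate
Product: 15 4-[(2,4-dimethoxy-6-pentylbenzoyl)oxy]-2-hydroxy-6-pentylbenzoic acid (target, CNP0139062.0)
Conditions: H2 (1 atm), 10% Pd/C, EtOAc, rt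
Reagents that add atoms: none
Why: Catalytic hydrogenolysis of the benzylic C–O bond frees the acid under neutral conditions that leave the aryl ester link, the methyl ethers and the phenol untouched, and the non-nucleophilic solvent excludes alcoholysis of the depside.

**Compound list**

1 | 1-bromopentane | CCCCCBr | starting material
2 | pentylmagnesium bromide | CCCCC[Mg]Br | intermediate
3 | 1-fluoro-3,5-dimethoxybenzene | COc1cc(F)cc(OC)c1 | starting material
4 | carbon dioxide | O=C=O | starting material
5 | 2-fluoro-4,6-dimethoxyphenyllithium (2-lithio-1-fluoro-3,5-dimethoxybenzene) | COc1cc(F)c([Li])c(OC)c1 | intermediate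
6 | 3,5-dimethoxybenzyne | COC1=CC(OC)=CC#C1 | intermediate
7 | 2,4-dimethoxy-6-pentylphenylmagnesium bromide | CCCCCc1cc(OC)cc(OC)c1[Mg]Br | intermediate
8 | 2,4-dimethoxy-6-pentylbenzoic acid | CCCCCc1cc(OC)cc(OC)c1C(=O)O | intermediate
9 | olivetol (5-pentylbenzene-1,3-diol) | CCCCCc1cc(O)cc(O)c1 | starting material
10 | olivetolic acid (2,4-dihydroxy-6-pentylbenzoic acid) | CCCCCc1cc(O)cc(O)c1C(=O)O | intermediate
11 | benzyl bromide | BrCc1ccccc1 | starting material
12 | benzyl olivetolate (benzyl 2,4-dihydroxy-6-pentylbenzoate) | CCCCCc1cc(O)cc(O)c1C(=O)OCc1ccccc1 | intermediate
13 | 2,4-dimethoxy-6-pentylbenzoic trifluoroacetic anhydride (mixed trifluoroacetic anhydride) | CCCCCc1cc(OC)cc(OC)c1C(=O)OC(=O)C(F)(F)F | intermediate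
14 | benzyl 4-[(2,4-dimethoxy-6-pentylbenzoyl)oxy]-2-hydroxy-6-pentylbenzoate | CCCCCc1cc(OC(=O)c2c(CCCCC)cc(OC)cc2OC)cc(O)c1C(=O)OCc1ccccc1 | intermediate
15 | 4-[(2,4-dimethoxy-6-pentylbenzoyl)oxy]-2-hydroxy-6-pentylbenzoic acid | CCCCCc1cc(OC(=O)c2c(CCCCC)cc(OC)cc2OC)cc(O)c1C(=O)O | target

Total step count: 6. Longest linear sequence: 4 steps (1 → 2 → 8 → 14 → 15, or equally 9 → 10 → 12 → 14 → 15).

**Steps most likely to fail**

Step 2 carries the most risk.
- Deprotonation may occur partly between the two methoxys instead of next to fluorine.
- The aryne may be captured by aryl-metal species already in the flask instead of by the pentyl reagent.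
- β-Hydride transfer from the Grignard reagent may merely reduce the aryne.
- The surplus Grignard reagent is carboxylated as well, so the product has to be freed from an aliphatic acid by crystallisation or under vacuum.

The fallback drops the aryne and draws ring A from the ring B building block. Setting out from 12, both phenols are methylated (MeI, K2CO3, DMF, 50 °C) to give benzyl 2,4-dimethoxy-6-pentylbenzoate F1. Hydrogenolysis (H2, Pd/C, EtOAc, rt) then comes back to the route at 8.

Step 3 is next.
- Conversion may be incomplete.
- Carboxylation may take place between the two hydroxyls.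
- CO2 may be lost again during work-up.

The fallback replaces direct carboxylation by formylation and oxidation. Setting out from 9, Vilsmeier–Haack reaction (POCl3, DMF, 0 °C → rt) leads to (2,4-dihydroxy-6-pentylbenzylidene)dimethyliminium chloride F2. Water hydrolyses this to 2,4-dihydroxy-6-pentylbenzaldehyde F3. Pinnick oxidation (NaClO2, NaH2PO4, sulfamic acid as chlorine scavenger, DMSO–H2O, rt) comes back to the route at 10.

Step 5 is third.
- The phenol may be trifluoroacetylated instead of aroylated.
- The acylium ion may C-acylate the electron-rich ring B.
- Acid may induce loss of CO2 from the ring A acid.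
- Acylation may occur at both hydroxyls.

The fallback leaves the acidic acylium regime for a base-mediated acylation with an isolated acyl donor. Setting out from 8, oxalyl chloride with catalytic DMF in CH2Cl2 gives 2,4-dimethoxy-6-pentylbenzoyl chloride F4. This is added to 12 and K2CO3 in acetone, where only the more acidic, unchelated 4-hydroxyl is ionised, and the sequence comes back to the route at 14.

**Further compounds**

F1 | step 2 | benzyl 2,4-dimethoxy-6-pentylbenzoate | CCCCCc1cc(OC)cc(OC)c1C(=O)OCc1ccccc1
F2 | step 3 | (2,4-dihydroxy-6-pentylbenzylidene)dimethyliminium chloride | CCCCCc1cc(O)cc(O)c1C=[N+](C)C.[Cl-]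
F3 | step 3 | 2,4-dihydroxy-6-pentylbenzaldehyde | CCCCCc1cc(O)cc(O)c1C=O
F4 | step 5 | 2,4-dimethoxy-6-pentylbenzoyl chloride | CCCCCc1cc(OC)cc(OC)c1C(=O)Cl
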